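I decide to carry one number through this flask, and to read it from the midnight run.

- midnight: Q 1 M; E 40 mM; run made earlier
- flask: Q 1.0 M; E 20 mM; time 15 d

midnight run (percent of the Q charged)

| time / d | D / % | J / % |
|---|---|---|
| 0.250 | 1 | 9 |
| 0.500 | 0 | 10 |
| 1.25 | 4 | 21 |
| 3.00 | 16 | 25 |

(readings scatter by 2 percentage points)

- what was read earlier has a scatter of 2 percentage points, one standard deviation
- no earlier run changes the charge of E; that part of a forecast is a guess

* ratio of D to J at 2.0 h
* ratio of D to J at 15 d
* which of D and J there is more of at 15 d

At 3.00 d the midnight run reads D 16% and J 25% of the charge, so S = 0.640, a reading of the D made per J made, a selectivity factor. If E serves both routes alike, it cancels from S, and going from 40 mM to 20 mM of E changes the pace and leaves the split; that is a guess, since no earlier run changes E. S stands below one, so I commit to a ratio near 0.640 at 15 d, with J ahead.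

Was one number enough? No: the ratio in the midnight run reads 0.111 at 0.250 d and 0.190 at 1.25 d, so D lags there. I therefore put the ratio at 2.0 h below that first reading, whose D lies within the scatter. The last interval of the midnight run reads 3.00 D per J, but on a J gain of 4 percentage points, against a scatter of 2 points on each of its two readings, so I stay with S.

The forecast differs: “That pattern reads as sequential, Q→J→D”. It gives 0.01 at 2.0 h, 2 at 15 d, and D ahead.

The flask gives 0.0332 at 2.0 h and 0.702 at 15 d, with J ahead: J 26.7%, D 18.7%.

    2 X → G (k = 0.0189 M⁻¹ h⁻¹)
    Q + E → E + J (k = 0.303 M⁻¹ h⁻¹)
    E + X → E + D (k = 0.171 M⁻¹ h⁻¹)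
    Q ⇌ X (K = 1.71, k = 0.0592 h⁻¹)

Here J is an end product, made from Q, and D is made from X, with E in both steps. S keeps the scatter of its two readings, and it stands beside the flask's 0.702 at 15 d. The same reckoning on a neighbour flask charged with 0.0080 M of E again says a ratio near 0.640, J ahead. That neighbour gives 0.716, with J at 13.1% and D at 9.38%.

All runs were generated by integration for substances that don't exist; noise was put on by code.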